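**Strategy.** The route rests on cutting ring C (C8, C9, C11, C12, C13, C14) out of the target by a retro-[4+2] across C8–C14 and C9–C11. A spiro-fused, α-acetylated α,β-unsaturated δ-lactone, in which C8 is flanked by the lactone carbonyl C7 and the future C15 ketone, takes up buta-1,3-diene in a Lewis-acid-catalysed Diels–Alder reaction: the C8–C14 bond closes ring C, creates the quaternary C8 and the C9 stereocentre in one operation, and leaves the C12=C13 alkene for a palladium-mediated closure of ring D. Ring A with its C5 stereocentre comes from an organocatalytic Michael–aldol annulation.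

Key step: step 6

Atom labels (ent-kaurane numbering, used throughout): C1 = CH–OAc; C2, C3 = ring A CH2; C4 = CMe2; C5 = CH bearing the carboxyl C6; C10 = spiro carbon; C20 = OCH2; C7 = lactone C=O; C8 = quaternary carbon between C7 and C15; C9 = CH between C8 and C10; C11, C12 = CH2–CH2; C13 = bridgehead CH; C14 = CH2 between C8 and C13; C15 = ketone; C16 = CH(CH3); C17 = that methyl. Ring A = C1–C5 and C10; ring C = C8, C9, C11–C14; ring D = C8, C14, C13, C16, C15.

Assumption: the (1R,2R)-configured amine–thiourea catalyst is taken to give the (S)-configured Michael adduct; the induction is catalyst-controlled, so the mirror-image catalyst would be used if the sense were opposite.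

Step 1
Reactants: 1 (E)-4-oxopent-2-enoic acid
Product: 2 benzyl (E)-4-oxopent-2-enoate
Conditions: BnBr, KHCO3, DMF, rt
Reagents that add atoms: benzyl bromide, BrCc1ccccc1
Why: SN2 O-alkylation of the carboxylate (esterification) under mildly basic conditions should leave the enone untouched and install an ester that the last hydrogenation removes.

Step 2
Reactants: 2 benzyl (E)-4-oxopent-2-enoate; 3 2-methylpropanal
Product: 5 benzyl (1S)-2,2-dimethyl-5-oxocyclohex-3-ene-1-carboxylate, via keto aldehyde Michael adduct 4 (not isolated)
Conditions: 1-[(1R,2R)-2-aminocyclohexyl]-3-[3,5-bis(trifluoromethyl)phenyl]thiourea (10 mol%), PhCO2H (10 mol%), toluene, rt; then TsOH·H2O (10 mol%), toluene, 80 °C, removal of water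
Reagents that add atoms: none
Why: Organocatalytic enamine Michael addition of the α-branched aldehyde to the carbon β to the ketone (α to the ester) of the 4-oxo-enoate, with the thiourea holding the acceptor so that one face is attacked and C5 forms as (S), followed by acid-catalysed intramolecular aldol condensation of the methyl ketone onto the neopentyl aldehyde (Robinson-type annulation), should close ring A.

Step 3
Reactants: 5 benzyl (1S)-2,2-dimethyl-5-oxocyclohex-3-ene-1-carboxylate
Product: 6 benzyl (1S)-2,2-dimethyl-5-oxo-6-{[2-(trimethylsilyl)ethoxy]methyl}cyclohex-3-ene-1-carboxylate (both epimers at C10)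
Conditions: LiN(iPr)2, THF, −78 °C; then ClCH2OCH2CH2SiMe3, −78 to −30 °C
Reagents that add atoms: 2-(trimethylsilyl)ethoxymethyl chloride, C[Si](C)(C)CCOCCl
Why: Kinetic α′-deprotonation of the enone at C10 (the only enolisable position of the ketone, C2 being vinylic and C4 quaternary) and C-alkylation of the cross-conjugated lithium enolate with the chloromethyl ether should put C20 in place as a masked hydroxymethyl group; the new C10 centre is planarised again in step 4.

Step 4
Reactants: 6 the alkylated enone; 7 ethyl 2-(ethoxymethylidene)-3-oxobutanoate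
Product: 8 benzyl 6-(2-acetyl-3-ethoxy-3-oxoprop-1-en-1-yl)-2,2-dimethyl-5-oxo-6-{[2-(trimethylsilyl)ethoxy]methyl}cyclohex-3-ene-1-carboxylate (C5 as in 5; alkenyl group on C10 trans and CH2O group cis to the ester; E/Z mixture)
Conditions: LiN(iPr)2, THF, −78 °C; then 7, −78 to −30 °C; then H2O
Reagents that add atoms: none
Why: Regiodefined deprotonation at C10 and Michael addition–elimination of the enolate to the alkoxymethylene β-keto ester should create the quaternary C10, the electrophile entering anti to the neighbouring C5 ester so that C9 ends trans and C20 cis to it.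

Step 5
Reactants: 8 the C10-quaternary alkylidene β-keto ester
Product: 10 benzyl 4-acetyl-8,8-dimethyl-3,11-dioxo-2-oxaspiro[5.5]undeca-4,9-diene-7-carboxylate (spiro dienophile; C9 trans and C20 cis to the ester), via hydroxy ester 9 (not isolated)
Conditions: BF3·OEt2, CH2Cl2, 0 °C to rt; H2O work-up; then TsOH·H2O (cat.), toluene, 60 °C
Reagents that add atoms: none
Why: Lewis-acid-induced β-silyl fragmentation of the 2-(trimethylsilyl)ethyl ether should free the C20 alcohol, which then lactonises onto the ethyl ester (acid-catalysed transesterification to the six-membered lactone, the alkylidene β-dicarbonyl equilibrating E/Z under acid) without touching a stereocentre.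

Step 6
Reactants: 10 the spiro dienophile; 11 buta-1,3-diene
Product: 12 cis-fused Diels–Alder adduct (ring C cyclohexene with C12=C13, fused to the δ-lactone at C8–C9; acetyl on C8 cis to H9; C11 and C14 on the lactone face of C1)
Conditions: buta-1,3-diene (10 equiv), SnCl4 (0.3 equiv), CH2Cl2, −78 to −20 °C
Reagents that add atoms: none
Why: SnCl4 chelates the C7 and C15 carbonyls of the alkylidene β-keto lactone and the diene adds in an asynchronous, concerted [4+2] Diels–Alder reaction in which the C9–C11 bond runs ahead and the C8–C14 bond then closes ring C. The closest known reactions are the Lewis-acid-catalysed cycloadditions of butadiene to 2-acyl- and 2-alkoxycarbonyl-cycloalk-2-enones and to alkylidene β-keto esters that carry a quaternary γ-carbon. Ring C closes as a six-membered ring by suprafacial cycloaddition to the Z-configured endocyclic alkene, so the lactone/ring C fusion is cis and the acetyl group on C8 and H9 end on the same face. The configuration of C8 and C9 relative to the spiro carbon C10 should be controlled by the diene approaching the lactone face flanked by the flat C1 carbonyl, anti to the C5 methine whose benzyl ester and neighbouring C4 methyl shield the other face. The step needs site selectivity for C8=C9 over the ring A enone C2=C3, which the double activation of C8=C9 and the neopentyl β-carbon C3 secure, while regio- and endo/exo selectivity do not arise with the symmetrical, unsubstituted diene.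

Step 7
Reactants: 12 the Diels–Alder adduct
Product: 13 tert-butyldimethylsilyl enol ether of the C8 acetyl group (C15(OSi)=C16H2)
Conditions: TBSOTf, Et3N, CH2Cl2, 0 °C
Reagents that add atoms: tert-butyldimethylsilyl trifluoromethanesulfonate, CC(C)(C)[Si](C)(C)OS(=O)(=O)C(F)(F)F
Why: Soft enolisation with silyl triflate and amine should convert the methyl ketone, the only enolisable carbonyl (the ring A enone has no α′ or γ hydrogen and C8 is quaternary), into its silyl enol ether, which protects C15 from hydride in step 8 and is the nucleophile of step 10.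

Step 8
Reactants: 13 the silyl enol ether
Product: 14 C1 allylic alcohol (hydroxyl cis to C20 and to the C5 ester)
Conditions: NaBH4, CeCl3·7H2O, MeOH/CH2Cl2, −78 °C
Reagents that add atoms: none
Why: Luche 1,2-reduction of the ring A enone, with hydride expected to add axially, anti to the pseudo-axial C20 methylene on the spiro carbon, so that the C1 hydroxyl ends cis to C20 and to the C5 ester.

Step 9
Reactants: 14 the allylic alcohol
Product: 15 C1 acetate
Conditions: Ac2O, pyridine, DMAP (cat.), CH2Cl2, rt
Reagents that add atoms: acetic anhydride, CC(=O)OC(C)=O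
Why: DMAP-catalysed O-acylation of the secondary allylic alcohol with retention at C1, under conditions that the silyl enol ether should tolerate.

Step 10
Reactants: 15 the acetate
Product: 16 tetracyclic ketone (bicyclo[3.2.1]octenone: C16H2 bonded to C13, C15 ketone, C11=C12 alkene)
Conditions: Pd(OAc)2 (1.1 equiv), MeCN, rt
Reagents that add atoms: none
Why: Oxidative cycloalkenylation with divalent palladium (Saegusa-type palladium enolate, syn carbopalladation of the C12=C13 alkene in the 5-exo sense, then β-hydride elimination towards C11 since the bridgehead cannot become olefinic) should join C16 to C13 on the ring C face that carries the acetyl group, which fixes the bridgehead C13 and gives the bicyclo[3.2.1]octenone.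

Step 11
Reactants: 16 the tetracyclic ketone
Product: 17 16-methylene-15-ketone (exocyclic enone C16=C17)
Conditions: (CH2O)n, PhNHMe·CF3CO2H, THF, 65 °C
Reagents that add atoms: paraformaldehyde (delivers formaldehyde), C=O
Why: Mannich-type α-methylenation (aminomethylation by the iminium ion from formaldehyde and N-methylaniline, then elimination of the amine) at C16, the only enolisable position next to the C15 ketone, should give the exocyclic enone.

Step 12
Reactants: 17 the exocyclic enone
Product: 18 the target
Conditions: H2 (1 atm), 10% Pd/C, EtOAc, rt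
Reagents that add atoms: none
Why: Heterogeneous catalytic hydrogenation should saturate C2=C3, C11=C12 and C16=C17 and hydrogenolyse the benzyl ester in one operation, hydrogen adding to the exocyclic alkene from the open exo face (the side of the one-carbon bridge C14) so that the C17 methyl ends endo, towards C11 and C12, as in the target.

**Compound list**

1 | (E)-4-oxopent-2-enoic acid | CC(=O)/C=C/C(=O)O | starting material
2 | benzyl (E)-4-oxopent-2-enoate | CC(=O)/C=C/C(=O)OCc1ccccc1 | intermediate
3 | 2-methylpropanal | CC(C)C=O | starting material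
4 | benzyl (2S)-2-(2-methyl-1-oxopropan-2-yl)-4-oxopentanoate (keto aldehyde Michael adduct) | CC(=O)C[C@H](C(=O)OCc1ccccc1)C(C)(C)C=O | intermediate (not isolated)
5 | benzyl (1S)-2,2-dimethyl-5-oxocyclohex-3-ene-1-carboxylate (ring A enone) | O=C1C=CC(C)(C)[C@@H](C(=O)OCc2ccccc2)C1 | intermediate
6 | benzyl (1S)-2,2-dimethyl-5-oxo-6-{[2-(trimethylsilyl)ethoxy]methyl}cyclohex-3-ene-1-carboxylate (both epimers at C10) | O=C1C=CC(C)(C)[C@@H](C(=O)OCc2ccccc2)C1COCC[Si](C)(C)C | intermediate
7 | ethyl 2-(ethoxymethylidene)-3-oxobutanoate | CCOC=C(C(C)=O)C(=O)OCC | starting material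
8 | benzyl 6-(2-acetyl-3-ethoxy-3-oxoprop-1-en-1-yl)-2,2-dimethyl-5-oxo-6-{[2-(trimethylsilyl)ethoxy]methyl}cyclohex-3-ene-1-carboxylate (alkenyl trans, CH2O cis to the ester; E/Z mixture) | O=C1C=CC(C)(C)[C@@H](C(=O)OCc2ccccc2)[C@@]1(C=C(C(C)=O)C(=O)OCC)COCC[Si](C)(C)C | intermediate
9 | benzyl 6-(2-acetyl-3-ethoxy-3-oxoprop-1-en-1-yl)-6-(hydroxymethyl)-2,2-dimethyl-5-oxocyclohex-3-ene-1-carboxylate (hydroxy ester, configured as 8) | O=C1C=CC(C)(C)[C@@H](C(=O)OCc2ccccc2)[C@@]1(C=C(C(C)=O)C(=O)OCC)CO | intermediate (not isolated)
10 | benzyl 4-acetyl-8,8-dimethyl-3,11-dioxo-2-oxaspiro[5.5]undeca-4,9-diene-7-carboxylate (spiro dienophile; C9 trans, C20 cis to the ester) | O=C1C=CC(C)(C)[C@@H](C(=O)OCc3ccccc3)[C@@]12COC(=O)C(C(C)=O)=C2 | intermediate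
11 | buta-1,3-diene | C=CC=C | starting material
12 | cis-fused Diels–Alder adduct (C12=C13 cyclohexene on the lactone; acetyl on C8 cis to H9; ring A enone and benzyl ester retained) | O=C1C=CC(C)(C)[C@@H](C(=O)OCc4ccccc4)[C@@]12COC(=O)[C@@]3(C(C)=O)CC=CC[C@@H]23 | intermediate
13 | tert-butyldimethylsilyl enol ether of 12 | O=C1C=CC(C)(C)[C@@H](C(=O)OCc4ccccc4)[C@@]12COC(=O)[C@@]3(C(=C)O[Si](C)(C)C(C)(C)C)CC=CC[C@@H]23 | intermediate
14 | C1 allylic alcohol (OH cis to C20 and to the ester) | O[C@H]1C=CC(C)(C)[C@@H](C(=O)OCc4ccccc4)[C@@]12COC(=O)[C@@]3(C(=C)O[Si](C)(C)C(C)(C)C)CC=CC[C@@H]23 | intermediate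
15 | C1 acetate of 14 | CC(=O)O[C@H]1C=CC(C)(C)[C@@H](C(=O)OCc4ccccc4)[C@@]12COC(=O)[C@@]3(C(=C)O[Si](C)(C)C(C)(C)C)CC=CC[C@@H]23 | intermediate
16 | tetracyclic 15-ketone with C11=C12 and C2=C3 alkenes (benzyl ester, C1 acetate) | CC(=O)O[C@H]1C=CC(C)(C)[C@@H](C(=O)OCc4ccccc4)[C@@]12COC(=O)[C@@]13C[C@@H](C=C[C@H]12)CC3=O | intermediate
17 | 16-methylene derivative of 16 (exocyclic enone) | CC(=O)O[C@H]1C=CC(C)(C)[C@@H](C(=O)OCc4ccccc4)[C@@]12COC(=O)[C@@]13C[C@@H](C=C[C@H]12)C(=C)C3=O | intermediate
18 | target (1-acetoxy-15-oxo-6,7-seco-ent-kauran-7,20-olid-6-oic acid, 16-methyl endo) | CC(=O)O[C@H]1CCC(C)(C)[C@@H](C(=O)O)[C@@]12COC(=O)[C@@]13C[C@@H](CC[C@H]12)[C@@H](C)C3=O | target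

**Step count:** 12 steps in total. **Longest linear sequence:** 12 steps (1 to 18); the route is linear, with 3, 7 and 11 entering as commercial reactants.

**Steps most likely to fail**

Step 4. The tertiary, β-alkoxy lithium enolate of 6 may be too hindered to add to the trisubstituted acceptor carbon of 7, or may simply transfer a proton to the acetyl group of 7. The fallback sets out from 6 and comes back at 10; it brings C9 in as a small formyl group and closes the lactone ring through the C8=C9 bond instead. The enolate of 6 (LiN(iPr)2, THF, −78 °C) is C-formylated with 2,2,2-trifluoroethyl formate, anti to the ester, to give the quaternary keto aldehyde F1. BF3·OEt2 in CH2Cl2 removes the silylethyl group to give the hydroxy aldehyde F2. Heating with 2,2,6-trimethyl-4H-1,3-dioxin-4-one in toluene at 110 °C (acetylketene transfer) acylates the alcohol to the acetoacetate F3. Piperidinium acetate then effects an intramolecular Knoevenagel condensation between the aldehyde and the active methylene, which should give 10.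

Step 6. The Lewis acid may polymerise the diene faster than the cycloaddition proceeds at the neopentyl carbon C9, and warming to force the reaction would erode the facial selectivity. The fallback sets out from 10 and comes back at 12; it keeps a [4+2] closure of ring C through C8–C14 but uses an electron-rich diene without Lewis acid and then removes the extra oxygen. 10 and 2-(trimethylsilyloxy)buta-1,3-diene in toluene at 80 °C should give the silyl enol ether adduct F4, the nucleophilic diene terminus bonding to C9 so that the oxygen sits on C12 and the alkene is C12=C13. CsF and N-phenylbis(trifluoromethanesulfonimide) in DME convert it regiospecifically into the enol triflate F5. Pd(OAc)2, PPh3, Bu3N and HCO2H in DMF at 60 °C (formate reduction of the C–OTf bond by zerovalent palladium) should then give 12.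

Step 2. The catalytic Michael addition sets the absolute configuration of the whole route; the thiourea may fail to differentiate the faces of this acceptor class, or background addition through an achiral enamine may lower the enantiomeric purity. The fallback sets out from 3 and comes back at 4; it replaces catalytic hydrogen-bond control by a stoichiometric chiral enamine (Stork enamine Michael addition with an auxiliary). 3 is condensed with (2S)-2-(methoxymethyl)pyrrolidine (toluene, removal of water) to the enamine F6, which is added to 2 in toluene at −20 °C; hydrolysis with aqueous AcOH should release 4, which is closed to 5 with TsOH·H2O as in step 2. The antipodal auxiliary is used if the sense of induction is opposite.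

Further compounds
F1 | step 4 | benzyl 6-formyl-2,2-dimethyl-5-oxo-6-{[2-(trimethylsilyl)ethoxy]methyl}cyclohex-3-ene-1-carboxylate (formyl trans to the ester) | O=C1C=CC(C)(C)[C@@H](C(=O)OCc2ccccc2)[C@@]1(C=O)COCC[Si](C)(C)C
F2 | step 4 | benzyl 6-formyl-6-(hydroxymethyl)-2,2-dimethyl-5-oxocyclohex-3-ene-1-carboxylate | O=C1C=CC(C)(C)[C@@H](C(=O)OCc2ccccc2)[C@@]1(C=O)CO
F3 | step 4 | benzyl 6-formyl-2,2-dimethyl-5-oxo-6-[(3-oxobutanoyloxy)methyl]cyclohex-3-ene-1-carboxylate | O=C1C=CC(C)(C)[C@@H](C(=O)OCc2ccccc2)[C@@]1(C=O)COC(=O)CC(C)=O
F4 | step 6 | C12 trimethylsilyl enol ether analogue of 12 (C12(OSiMe3)=C13) | O=C1C=CC(C)(C)[C@@H](C(=O)OCc4ccccc4)[C@@]12COC(=O)[C@@]3(C(C)=O)CC=C(O[Si](C)(C)C)C[C@@H]23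
F5 | step 6 | C12 enol triflate analogue of 12 | O=C1C=CC(C)(C)[C@@H](C(=O)OCc4ccccc4)[C@@]12COC(=O)[C@@]3(C(C)=O)CC=C(OS(=O)(=O)C(F)(F)F)C[C@@H]23
F6 | step 2 | (2S)-2-(methoxymethyl)-1-(2-methylprop-1-en-1-yl)pyrrolidine | COC[C@@H]1CCCN1C=C(C)C
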